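The readings are calculated with made-up constants, and the scatter is random.

The end yields of elm and cedar, 17.3% and 21.8%, tempt me to call partner a weak lever, but they join two stretches of each run, so I reckon the stretch on the plateau apart from the small remainder after it.

| setting | elm | cedar | flask |
|---|---|---|---|
| solid substrate | 0.020 M | 0.020 M | 0.020 M |
| partner | 1 equiv | 1.5 equiv | 2.00 equiv |
| remark | run made earlier | run made earlier |  |
| time |  |  | 8.0 h |

| run | time / h | target / % | dissolved substrate / % |
|---|---|---|---|
| elm | 1.00 | 3.1 | 14.0 |
| elm | 2.50 | 6.1 | 11.7 |
| elm | 3.00 | 6.5 | 12.2 |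
| elm | 5.00 | 11.1 | 13.3 |
| elm | 6.00 | 15.9 | 8.3 |
| elm | 8.00 | 17.3 | 2.8 |
| cedar | 1.00 | 3.8 | 12.6 |
| cedar | 2.50 | 6.8 | 11.7 |
| cedar | 3.00 | 9.8 | 11.7 |
| cedar | 5.00 | 17.0 | 12.7 |
| cedar | 6.00 | 21.8 | 6.2 |
| cedar | 8.00 | 21.8 | 0.1 |

(standard deviation of a reading: 1 percentage point)

* target at 8.0 h, in percent of the solid substrate charged
* concentration of dissolved substrate in solution at 8.0 h, in percent of saturation

- as a solid, counted per litre of solution: solid substrate
- what was read earlier has a scatter of 1 percentage point, one standard deviation
- at the start none of the solid substrate is in solution
- dissolved substrate means what is dissolved; the solid is not counted in it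

In elm and cedar the dissolved substrate holds a plateau up to 5.00 h and then falls, so I take that time as the life of the solid, t_s. Against it I set the conversion time τ, the hours in which the plateau's target rate would turn the whole charge into target: 44.6 h at 1 equiv, from the two runs' readings at t_s taken per equivalent, 11.1% and 11.3%. These agree, so τ goes inversely with partner, and this flask has 22.3 h. Then t_s/τ gives 22.4%; the correction, the target gained after t_s, averages 5.5 percentage points, so I commit to 27.9%. The forecast, lower than my figure, says 27% (23% to 32%) and 6% of saturation (0% to 20%), holding that “most substrate leaves by a partner-independent side path”.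

    2 dissolved substrate → side product A (k = 2.90 /M/min)
    solid substrate + target → side product B (k = 0.770 /M/min)
    solid substrate ⇌ dissolved substrate, rate k3*(cs3 - [dissolved substrate]) while solid is left; crystals form when [dissolved substrate] > cs3 (solubility = 6.60 mM, k = 0.0130 /min)
    dissolved substrate + partner → target (k = 0.330 /M/min)

The flask gives 28.8% and 2.32% of saturation, inside both forecast ranges. While solid substrate stood in the flask, 15.7% of it at 4.00 h, dissolved substrate was made 1.01 times as fast as it was used at 2.33 h, it stood at 34.5% of saturation at 4.00 h, and target had by then reached 16.7% against the 17.9% that τ gives. With the solid at 0% by 8.00 h, the flask's dissolved substrate stood at 0.766%, and for the neighbouring flask with 1.20 equiv of partner, τ and the same correction give 19.0%, where that neighbouring flask holds 19.8%.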